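**Plan**

- The target is 3α-acetoxy-15-hydroxylabda-8(17),13E-dien-18-oic acid (3R,4S,5R,9S,10R). Its trans-fused rings A and B (C1–C10), the oxygen on C3, a C4 carrying CH3 and the equatorial oxidised carbon C18, and the exocyclic C8=C17 methylene next to C9 are the imprint of a chair–chair folded acyclic C20 chain whose terminal (E)-methyl is oxygenated. This pattern is what lets one cationic cascade build the bicycle.
- Retrosynthesis: after functional-group adjustment (C18 CO2H from CH2OSi, 3α-OAc from the 3β-alcohol via the ketone), C4–C5 and C9–C10 are cut together to an acyclic (3S,4S)-epoxy polyene with Me3Si on C17. Then C9–C11 and C8–C17 are cut (alkyne carbocupration/alkylation), then C6–C7 (propargylation).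
- Forward: geranyl acetate is hydroxylated at C18, epoxidised, brominated at C6 and propargylated. The alkyne, a Me3SiCH2 copper reagent and a C11–C15 iodide from but-3-yn-1-ol are joined in one operation. Ring A and then ring B close in a single Lewis-acid cascade, after which C3 and C18 are adjusted.
- Stereochemistry: C3 and C4 come from the Sharpless epoxide (L-(+)-tartrate) and its anti opening; C5, C10 and C9 from the chair–chair fold of the trans-disposed alkenes; the final 3α configuration from equatorial hydride delivery to the 3-ketone. Alkene geometry comes from geranyl acetate, syn-carbocupration and syn-carboalumination.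

Key step: step 14

Remark: labdane numbering is used for all compounds, acyclic ones included. The C8=C9 alkene of the allylsilane is formally Z (CH2SiMe3 outranks C7) although the carbon chain runs trans across it. (Trimethylsilyl)methylmagnesium chloride is taken as a commercial solution.

**Route**

Step 1
Reactants: 1 geranyl acetate
Product: 2 (2E,6E)-8-hydroxy-3,7-dimethylocta-2,6-dien-1-yl acetate
Conditions: SeO2 (cat.), t-BuOOH, salicylic acid (cat.), CH2Cl2, 0 °C to rt
Reagents that add atoms: tert-butyl hydroperoxide CC(C)(C)OO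
Why: Selenium dioxide allylic oxidation (ene reaction then [2,3]-shift) attacks the electron-rich terminal trisubstituted alkene at its (E)-methyl group, while the 2,3-alkene is deactivated by the allylic acetate.

Step 2
Reactants: 2 (2E,6E)-8-hydroxy-3,7-dimethylocta-2,6-dien-1-yl acetate
Product: 3 (2E)-5-[(2S,3S)-3-(hydroxymethyl)-3-methyloxiran-2-yl]-3-methylpent-2-en-1-yl acetate
Conditions: Ti(OiPr)4 (cat.), L-(+)-diethyl tartrate (cat.), t-BuOOH, 4 Å MS, CH2Cl2, −20 °C
Reagents that add atoms: tert-butyl hydroperoxide CC(C)(C)OO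
Why: Sharpless asymmetric epoxidation of the (E)-2-methyl allylic alcohol with the L-(+)-tartrate delivers oxygen to one alkene face and should set both epoxide carbons S (later C3 and C4), while the acetate-bearing alkene has no free allylic hydroxyl and stays untouched.

Step 3
Reactants: 3 (2E)-5-[(2S,3S)-3-(hydroxymethyl)-3-methyloxiran-2-yl]-3-methylpent-2-en-1-yl acetate
Product: 4 (2E)-5-[(2S,3S)-3-(tert-butyldimethylsilyloxymethyl)-3-methyloxiran-2-yl]-3-methylpent-2-en-1-yl acetate
Conditions: TBSCl, imidazole, DMF, 0 °C to rt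
Reagents that add atoms: tert-butyldimethylsilyl chloride CC(C)(C)[Si](C)(C)Cl
Why: Silyl ether formation masks O18 so that no alkoxide is available for a Payne rearrangement in the basic steps that follow and the oxygen cannot act as a nucleophile in the cyclization.

Step 4
Reactants: 4 (2E)-5-[(2S,3S)-3-(tert-butyldimethylsilyloxymethyl)-3-methyloxiran-2-yl]-3-methylpent-2-en-1-yl acetate
Product: 5 (2E)-5-[(2S,3S)-3-(tert-butyldimethylsilyloxymethyl)-3-methyloxiran-2-yl]-3-methylpent-2-en-1-ol
Conditions: K2CO3, MeOH, 0 °C to rt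
Reagents that add atoms: none
Why: Base-catalysed transesterification removes the acetate, and the trisubstituted epoxide and the silyl ether are inert to methanolic carbonate.

Step 5
Reactants: 5 (2E)-5-[(2S,3S)-3-(tert-butyldimethylsilyloxymethyl)-3-methyloxiran-2-yl]-3-methylpent-2-en-1-ol
Product: 7 tert-butyl{[(2S,3S)-3-[(3E)-5-bromo-3-methylpent-3-en-1-yl]-2-methyloxiran-2-yl]methoxy}dimethylsilane, via allylic mesylate 6 (not isolated)
Conditions: MsCl, Et3N, THF, −40 °C; then LiBr, −40 to 0 °C
Reagents that add atoms: lithium bromide [Li+].[Br-]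
Why: Mesylation followed by SN2 displacement with bromide gives the primary allylic bromide under buffered conditions below 0 °C, at which the epoxide is not opened and the alkene geometry is kept.

Step 6
Reactants: 7 tert-butyl{[(2S,3S)-3-[(3E)-5-bromo-3-methylpent-3-en-1-yl]-2-methyloxiran-2-yl]methoxy}dimethylsilane; 8 1-(trimethylsilyl)propyne
Product: 10 tert-butyldimethyl{[(2S,3S)-2-methyl-3-[(3E)-3-methyl-8-(trimethylsilyl)oct-3-en-7-yn-1-yl]oxiran-2-yl]methoxy}silane, via 3-lithio-1-(trimethylsilyl)propyne 9 (not isolated)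
Conditions: 8, n-BuLi, THF, −78 to −20 °C; then 7, −78 to −20 °C
Reagents that add atoms: none
Why: SN2 alkylation of the silyl-blocked propargyllithium by the primary allylic bromide forms C6–C7 at the propargylic terminus, and the trisubstituted epoxide does not react with this carbanion at low temperature.

Step 7
Reactants: 10 tert-butyldimethyl{[(2S,3S)-2-methyl-3-[(3E)-3-methyl-8-(trimethylsilyl)oct-3-en-7-yn-1-yl]oxiran-2-yl]methoxy}silane
Product: 11 tert-butyldimethyl{[(2S,3S)-2-methyl-3-[(3E)-3-methyloct-3-en-7-yn-1-yl]oxiran-2-yl]methoxy}silane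
Conditions: K2CO3, MeOH, rt
Reagents that add atoms: none
Why: Methanolysis of the alkynyl C–Si bond (protodesilylation) frees the terminal alkyne, while the O–Si ether and the epoxide are stable to these conditions.

Step 8
Reactants: 12 but-3-yn-1-ol
Product: 13 tert-butyl(but-3-yn-1-yloxy)dimethylsilane
Conditions: TBSCl, imidazole, CH2Cl2, 0 °C to rt
Reagents that add atoms: tert-butyldimethylsilyl chloride CC(C)(C)[Si](C)(C)Cl
Why: Silyl ether formation keeps the hydroxyl from consuming the organoaluminium reagent and lets the two oxygen termini of this fragment be told apart later.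

Step 9
Reactants: 13 tert-butyl(but-3-yn-1-yloxy)dimethylsilane
Product: 16 (2E)-5-(tert-butyldimethylsilyloxy)-3-methylpent-2-en-1-ol, via alkenyldimethylalane 14 (not isolated), via lithium alkenylalanate 15 (not isolated)
Conditions: Me3Al, Cp2ZrCl2 (cat.), CH2Cl2, 0 °C to rt; n-BuLi, THF, −78 °C; (CH2O)n, −78 °C to rt; aq. Rochelle salt
Reagents that add atoms: trimethylaluminium C[Al](C)C; paraformaldehyde (formaldehyde unit) C=O
Why: Negishi zirconium-catalysed carboalumination adds methyl and aluminium syn across the terminal alkyne with methyl on the internal carbon, and the alanate adds to formaldehyde with retention, which fixes the 13E alkene and installs C16 and C15.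

Step 10
Reactants: 16 (2E)-5-(tert-butyldimethylsilyloxy)-3-methylpent-2-en-1-ol
Product: 17 (2E)-5-(tert-butyldimethylsilyloxy)-1-(tert-butyldiphenylsilyloxy)-3-methylpent-2-ene
Conditions: TBDPSCl, imidazole, CH2Cl2, rt
Reagents that add atoms: tert-butyldiphenylsilyl chloride CC(C)(C)[Si](Cl)(c1ccccc1)c1ccccc1
Why: Silylation gives the allylic TBDPS ether at O15, chosen because it outlasts the acidic conditions that later remove the two TBS groups.

Step 11
Reactants: 17 (2E)-5-(tert-butyldimethylsilyloxy)-1-(tert-butyldiphenylsilyloxy)-3-methylpent-2-ene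
Product: 18 (3E)-5-(tert-butyldiphenylsilyloxy)-3-methylpent-3-en-1-ol
Conditions: PPTS, MeOH, rt
Reagents that add atoms: none
Why: Acid-catalysed solvolysis of silyl ethers is far faster for a primary TBS than for a primary TBDPS group, so only O11 is freed.

Step 12
Reactants: 18 (3E)-5-(tert-butyldiphenylsilyloxy)-3-methylpent-3-en-1-ol
Product: 19 tert-butyl{[(2E)-5-iodo-3-methylpent-2-en-1-yl]oxy}diphenylsilane
Conditions: I2, PPh3, imidazole, CH2Cl2, 0 °C to rt
Reagents that add atoms: iodine II
Why: Appel-type iodination displaces the alkoxyphosphonium ion by iodide in an SN2 step at a homoallylic carbon, so no allylic transposition can occur.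

Step 13
Reactants: 11 tert-butyldimethyl{[(2S,3S)-2-methyl-3-[(3E)-3-methyloct-3-en-7-yn-1-yl]oxiran-2-yl]methoxy}silane; 20 (trimethylsilyl)methylmagnesium chloride; 19 tert-butyl{[(2E)-5-iodo-3-methylpent-2-en-1-yl]oxy}diphenylsilane
Product: 23 (3S,4S)-3,4-epoxy-18-(tert-butyldimethylsilyloxy)-15-(tert-butyldiphenylsilyloxy)-17-(trimethylsilyl) acyclic tetraene [5(10)E,8Z,13E; labdane numbering], via (trimethylsilyl)methylcopper 21 (not isolated), via alkenylcopper 22 (not isolated)
Conditions: 20, CuBr·SMe2, Et2O/Me2S, −45 °C; 11, −45 to −20 °C; then 19, HMPA, P(OEt)3, −20 °C to rt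
Reagents that add atoms: none
Why: Normant carbocupration adds Me3SiCH2 and copper syn across the terminal alkyne with the silylmethyl group on the internal carbon C8, and alkylation of the alkenylcopper by the primary iodide with retention forms C9–C11 and so places CH2SiMe3 cis to C11, while the trisubstituted epoxide and the silyl ethers are inert to the non-basic organocopper.

Step 14
Reactants: 23 (3S,4S)-3,4-epoxy-18-(tert-butyldimethylsilyloxy)-15-(tert-butyldiphenylsilyloxy)-17-(trimethylsilyl) acyclic tetraene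
Product: 24 18-(tert-butyldimethylsilyloxy)-15-(tert-butyldiphenylsilyloxy)labda-8(17),13E-dien-3β-ol
Conditions: MeAlCl2, CH2Cl2, −78 °C; then Et3N, aq. NaHCO3
Reagents that add atoms: none
Why: MeAlCl2 binds the epoxide oxygen, the C4–O bond ionises with backside participation of the C5=C10 alkene, the C10 cation is captured by C9 of the allylsilane, and the β-silyl cation at C8 loses Me3Si to leave the C8=C17 methylene; this is a Lewis-acid epoxy-polyene bicyclization terminated by an allylsilane. Ring A closes 6-endo on the C5=C10 alkene (bond C4–C5) and ring B closes 6-endo on the C8=C9 alkene (bond C9–C10), both in a chair–chair fold. C3 keeps the configuration of the epoxide and becomes the equatorial 3β-alcohol, C4 is set by inversion so that the CH2OTBS group lying trans to the chain in the epoxide becomes the equatorial 4α substituent, C5 and C10 follow from anti addition across the E alkene (trans ring fusion), and C9 follows from the chair fold of the C8=C9 alkene whose chain runs trans (side chain equatorial, 9α-H). The step needs ionisation at C4 rather than at C3, which the tertiary centre and the alkene held five atoms away secure, and it needs the cascade to stop after two rings with a single alkene isomer, which the silicon on C17 secures because desilylation outruns attack by the remote C13=C14 alkene.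

Step 15
Reactants: 24 18-(tert-butyldimethylsilyloxy)-15-(tert-butyldiphenylsilyloxy)labda-8(17),13E-dien-3β-ol
Product: 25 18-(tert-butyldimethylsilyloxy)-15-(tert-butyldiphenylsilyloxy)labda-8(17),13E-dien-3-one
Conditions: Dess–Martin periodinane, NaHCO3, CH2Cl2, rt
Reagents that add atoms: none
Why: Dess–Martin oxidation converts the secondary alcohol into the ketone under neutral conditions that leave the alkenes and both silyl ethers alone, and the quaternary C4 cannot epimerise.

Step 16
Reactants: 25 18-(tert-butyldimethylsilyloxy)-15-(tert-butyldiphenylsilyloxy)labda-8(17),13E-dien-3-one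
Product: 26 18-(tert-butyldimethylsilyloxy)-15-(tert-butyldiphenylsilyloxy)labda-8(17),13E-dien-3α-ol
Conditions: LiBH(s-Bu)3, THF, −78 °C; then aq. NaOH, H2O2, 0 °C
Reagents that add atoms: none
Why: Hydride reduction with the bulky L-Selectride should follow the equatorial trajectory, because the axial approach is screened by the axial hydrogens on C1 and C5, and so should give the axial 3α-alcohol (C3 now R).

Step 17
Reactants: 26 18-(tert-butyldimethylsilyloxy)-15-(tert-butyldiphenylsilyloxy)labda-8(17),13E-dien-3α-ol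
Product: 27 18-(tert-butyldimethylsilyloxy)-15-(tert-butyldiphenylsilyloxy)labda-8(17),13E-dien-3α-yl acetate
Conditions: Ac2O, DMAP, pyridine, 40 °C
Reagents that add atoms: acetic anhydride CC(=O)OC(C)=O
Why: DMAP-catalysed acylation esterifies the hindered axial alcohol, the only free hydroxyl present, with retention at C3.

Step 18
Reactants: 27 18-(tert-butyldimethylsilyloxy)-15-(tert-butyldiphenylsilyloxy)labda-8(17),13E-dien-3α-yl acetate
Product: 28 3α-acetoxy-15-(tert-butyldiphenylsilyloxy)labda-8(17),13E-dien-18-ol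
Conditions: HF·pyridine, pyridine, THF, 0 °C to rt
Reagents that add atoms: none
Why: Desilylation with buffered HF·pyridine cleaves the TBS ether much faster than the TBDPS ether, and the mildly acidic medium disfavours acetyl migration from O3 to O18.

Step 19
Reactants: 28 3α-acetoxy-15-(tert-butyldiphenylsilyloxy)labda-8(17),13E-dien-18-ol
Product: 29 3α-acetoxy-15-(tert-butyldiphenylsilyloxy)labda-8(17),13E-dien-18-al
Conditions: Dess–Martin periodinane, NaHCO3, CH2Cl2, rt
Reagents that add atoms: none
Why: Dess–Martin oxidation stops at the aldehyde, which can neither epimerise nor eliminate acetate because C4 bears no hydrogen.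

Step 20
Reactants: 29 3α-acetoxy-15-(tert-butyldiphenylsilyloxy)labda-8(17),13E-dien-18-al
Product: 30 3α-acetoxy-15-(tert-butyldiphenylsilyloxy)labda-8(17),13E-dien-18-oic acid
Conditions: NaClO2, NaH2PO4, 2-methyl-2-butene, t-BuOH/H2O, rt
Reagents that add atoms: sodium chlorite [Na+].[O-]Cl=O
Why: Pinnick oxidation converts the hindered aldehyde into the acid, with 2-methyl-2-butene trapping HOCl so that the 8(17) and 13 alkenes are not chlorinated.

Step 21
Reactants: 30 3α-acetoxy-15-(tert-butyldiphenylsilyloxy)labda-8(17),13E-dien-18-oic acid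
Product: 31 3α-acetoxy-15-hydroxylabda-8(17),13E-dien-18-oic acid
Conditions: TBAF, AcOH, THF, 0 °C to rt
Reagents that add atoms: none
Why: Fluoride-mediated desilylation buffered with acetic acid frees the primary allylic alcohol without hydrolysing the hindered 3α-acetate.

**Compound list**

1 | geranyl acetate | CC(=O)OC/C=C(\C)CCC=C(C)C | starting material
2 | (2E,6E)-8-hydroxy-3,7-dimethylocta-2,6-dien-1-yl acetate | CC(=O)OC/C=C(\C)CC/C=C(\C)CO | intermediate
3 | (2E)-5-[(2S,3S)-3-(hydroxymethyl)-3-methyloxiran-2-yl]-3-methylpent-2-en-1-yl acetate | OC[C@]1(C)O[C@H]1CC/C(C)=C/COC(C)=O | intermediate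
4 | (2E)-5-[(2S,3S)-3-(tert-butyldimethylsilyloxymethyl)-3-methyloxiran-2-yl]-3-methylpent-2-en-1-yl acetate | CC(C)(C)[Si](C)(C)OC[C@]1(C)O[C@H]1CC/C(C)=C/COC(C)=O | intermediate
5 | (2E)-5-[(2S,3S)-3-(tert-butyldimethylsilyloxymethyl)-3-methyloxiran-2-yl]-3-methylpent-2-en-1-ol | CC(C)(C)[Si](C)(C)OC[C@]1(C)O[C@H]1CC/C(C)=C/CO | intermediate
6 | methanesulfonate of 5 (not isolated) | CC(C)(C)[Si](C)(C)OC[C@]1(C)O[C@H]1CC/C(C)=C/COS(C)(=O)=O | intermediate
7 | tert-butyl{[(2S,3S)-3-[(3E)-5-bromo-3-methylpent-3-en-1-yl]-2-methyloxiran-2-yl]methoxy}dimethylsilane | CC(C)(C)[Si](C)(C)OC[C@]1(C)O[C@H]1CC/C(C)=C/CBr | intermediate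
8 | 1-(trimethylsilyl)propyne | CC#C[Si](C)(C)C | starting material
9 | 3-lithio-1-(trimethylsilyl)propyne (not isolated) | [Li]CC#C[Si](C)(C)C | intermediate
10 | tert-butyldimethyl{[(2S,3S)-2-methyl-3-[(3E)-3-methyl-8-(trimethylsilyl)oct-3-en-7-yn-1-yl]oxiran-2-yl]methoxy}silane | CC(C)(C)[Si](C)(C)OC[C@]1(C)O[C@H]1CC/C(C)=C/CCC#C[Si](C)(C)C | intermediate
11 | tert-butyldimethyl{[(2S,3S)-2-methyl-3-[(3E)-3-methyloct-3-en-7-yn-1-yl]oxiran-2-yl]methoxy}silane | CC(C)(C)[Si](C)(C)OC[C@]1(C)O[C@H]1CC/C(C)=C/CCC#C | intermediate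
12 | but-3-yn-1-ol | C#CCCO | starting material
13 | tert-butyl(but-3-yn-1-yloxy)dimethylsilane | C#CCCO[Si](C)(C)C(C)(C)C | intermediate
14 | [(1E)-4-(tert-butyldimethylsilyloxy)-2-methylbut-1-en-1-yl]dimethylalane (not isolated) | C[Al](C)/C=C(\C)CCO[Si](C)(C)C(C)(C)C | intermediate
15 | lithium butyl[(1E)-4-(tert-butyldimethylsilyloxy)-2-methylbut-1-en-1-yl]dimethylaluminate (not isolated) | [Li+].CCCC[Al-](C)(C)/C=C(\C)CCO[Si](C)(C)C(C)(C)C | intermediate
16 | (2E)-5-(tert-butyldimethylsilyloxy)-3-methylpent-2-en-1-ol | OC/C=C(\C)CCO[Si](C)(C)C(C)(C)C | intermediate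
17 | (2E)-5-(tert-butyldimethylsilyloxy)-1-(tert-butyldiphenylsilyloxy)-3-methylpent-2-ene | CC(C)(C)[Si](C)(C)OCC/C(C)=C/CO[Si](c1ccccc1)(c1ccccc1)C(C)(C)C | intermediate
18 | (3E)-5-(tert-butyldiphenylsilyloxy)-3-methylpent-3-en-1-ol | OCC/C(C)=C/CO[Si](c1ccccc1)(c1ccccc1)C(C)(C)C | intermediate
19 | tert-butyl{[(2E)-5-iodo-3-methylpent-2-en-1-yl]oxy}diphenylsilane | ICC/C(C)=C/CO[Si](c1ccccc1)(c1ccccc1)C(C)(C)C | intermediate
20 | (trimethylsilyl)methylmagnesium chloride | C[Si](C)(C)C[Mg]Cl | starting material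
21 | (trimethylsilyl)methylcopper, MgBrCl complex (not isolated) | C[Si](C)(C)C[Cu] | intermediate
22 | (Z)-alkenylcopper at C9 with CH2SiMe3 on C8 (not isolated) | CC(C)(C)[Si](C)(C)OC[C@]1(C)O[C@H]1CC/C(C)=C/CC/C(C[Si](C)(C)C)=C/[Cu] | intermediate
23 | (3S,4S)-3,4-epoxy-18-(tert-butyldimethylsilyloxy)-15-(tert-butyldiphenylsilyloxy)-17-(trimethylsilyl) acyclic tetraene, 5(10)E,8Z,13E | CC(C)(C)[Si](C)(C)OC[C@]1(C)O[C@H]1CC/C(C)=C/CC/C(C[Si](C)(C)C)=C/CC/C(C)=C/CO[Si](c1ccccc1)(c1ccccc1)C(C)(C)C | intermediate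
24 | 18-(tert-butyldimethylsilyloxy)-15-(tert-butyldiphenylsilyloxy)labda-8(17),13E-dien-3β-ol | C=C1CC[C@@H]2[C@](C)(CC[C@H](O)[C@@]2(C)CO[Si](C)(C)C(C)(C)C)[C@H]1CC/C(C)=C/CO[Si](c1ccccc1)(c1ccccc1)C(C)(C)C | intermediate
25 | 18-(tert-butyldimethylsilyloxy)-15-(tert-butyldiphenylsilyloxy)labda-8(17),13E-dien-3-one | C=C1CC[C@@H]2[C@](C)(CCC(=O)[C@@]2(C)CO[Si](C)(C)C(C)(C)C)[C@H]1CC/C(C)=C/CO[Si](c1ccccc1)(c1ccccc1)C(C)(C)C | intermediate
26 | 18-(tert-butyldimethylsilyloxy)-15-(tert-butyldiphenylsilyloxy)labda-8(17),13E-dien-3α-ol | C=C1CC[C@@H]2[C@](C)(CC[C@@H](O)[C@@]2(C)CO[Si](C)(C)C(C)(C)C)[C@H]1CC/C(C)=C/CO[Si](c1ccccc1)(c1ccccc1)C(C)(C)C | intermediate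
27 | 18-(tert-butyldimethylsilyloxy)-15-(tert-butyldiphenylsilyloxy)labda-8(17),13E-dien-3α-yl acetate | C=C1CC[C@@H]2[C@](C)(CC[C@@H](OC(C)=O)[C@@]2(C)CO[Si](C)(C)C(C)(C)C)[C@H]1CC/C(C)=C/CO[Si](c1ccccc1)(c1ccccc1)C(C)(C)C | intermediate
28 | 3α-acetoxy-15-(tert-butyldiphenylsilyloxy)labda-8(17),13E-dien-18-ol | C=C1CC[C@@H]2[C@](C)(CC[C@@H](OC(C)=O)[C@@]2(C)CO)[C@H]1CC/C(C)=C/CO[Si](c1ccccc1)(c1ccccc1)C(C)(C)C | intermediate
29 | 3α-acetoxy-15-(tert-butyldiphenylsilyloxy)labda-8(17),13E-dien-18-al | C=C1CC[C@@H]2[C@](C)(CC[C@@H](OC(C)=O)[C@@]2(C)C=O)[C@H]1CC/C(C)=C/CO[Si](c1ccccc1)(c1ccccc1)C(C)(C)C | intermediate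
30 | 3α-acetoxy-15-(tert-butyldiphenylsilyloxy)labda-8(17),13E-dien-18-oic acid | C=C1CC[C@@H]2[C@](C)(CC[C@@H](OC(C)=O)[C@@]2(C)C(=O)O)[C@H]1CC/C(C)=C/CO[Si](c1ccccc1)(c1ccccc1)C(C)(C)C | intermediate
31 | 3α-acetoxy-15-hydroxylabda-8(17),13E-dien-18-oic acid, (3R,4S,5R,9S,10R) | C=C1CC[C@@H]2[C@](C)(CC[C@@H](OC(C)=O)[C@@]2(C)C(=O)O)[C@H]1CC/C(C)=C/CO | target

**Step count**

Total: 21 steps. Longest linear sequence: 16 steps (steps 1–7 and 13–21, from geranyl acetate); the iodide branch (steps 8–12) joins at step 13.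

**Steps most likely to fail**

Step 14. The allylsilane may be protodesilylated by the Lewis acid or by traces of HCl before ring B closes, and the cascade may halt after ring A; both processes would give monocyclic material or alkene isomers. The fallback exchanges the acid-labile terminator for a β-keto ester enol and sets out from bromide 7. Alkylation of the dianion of methyl acetoacetate (NaH, then n-BuLi, THF, 0 °C) at its terminal carbon should give methyl (6E)-9-[(2S,3S)-3-(tert-butyldimethylsilyloxymethyl)-3-methyloxiran-2-yl]-7-methyl-3-oxonon-6-enoate F1. Alkylation of F1 at C9 with iodide 19 (K2CO3, acetone, reflux) should give the C9-alkylated β-keto ester F2 as a mixture of C9 epimers. Treatment with MeAlCl2 in CH2Cl2 at −78 °C should then close rings A and B with the enol as terminator, a known variant of the epoxy-olefin cyclization, to give methyl 3β-hydroxy-8-oxo-18-(tert-butyldimethylsilyloxy)-15-(tert-butyldiphenylsilyloxy)-17-norlabd-13E-ene-9-carboxylate F3. Krapcho dealkoxycarbonylation (LiCl, wet DMSO, 140 °C) should give 3β-hydroxy-18-(tert-butyldimethylsilyloxy)-15-(tert-butyldiphenylsilyloxy)-17-norlabd-13E-en-8-one F4, with the C9 side chain settling in the equatorial position by enolisation. Wittig methylenation (Ph3P=CH2, THF) of F4 returns to the route at compound 24.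

Step 13. Alkylation of the alkenylcopper by the unactivated homoallylic iodide may be slow, so that protonolysis or dimerisation of the alkenylcopper and dehydrohalogenation of the iodide compete. The fallback separates the two bond formations and sets out from alkyne 11. The carbocupration is run as in step 13, but the alkenylcopper is quenched with I2 at −78 °C to give the (Z)-vinyl iodide tert-butyl{[(2S,3S)-3-[(3E,7Z)-8-iodo-3-methyl-7-(trimethylsilylmethyl)octa-3,7-dien-1-yl]-2-methyloxiran-2-yl]methoxy}dimethylsilane F5. Iodide 19 is converted with zinc dust and LiCl in THF into the alkylzinc iodide [(3E)-5-(tert-butyldiphenylsilyloxy)-3-methylpent-3-en-1-yl]zinc iodide F6. Negishi coupling of F5 with F6 under Pd(PPh3)4 catalysis in THF, which retains the alkene geometry, returns to the route at compound 23.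

Step 18. During selective desilylation the acetyl group may migrate from O3 to the newly freed O18, and the C15 silyl ether may be partly lost. The fallback oxidises C18 before the acetate is introduced and sets out from alcohol 26. HF·pyridine in THF/pyridine should give 15-(tert-butyldiphenylsilyloxy)labda-8(17),13E-diene-3α,18-diol F7. TEMPO (cat.) with PhI(OAc)2 in CH2Cl2, which is selective for the primary over the hindered axial secondary alcohol, should give 3α-hydroxy-15-(tert-butyldiphenylsilyloxy)labda-8(17),13E-dien-18-al F8. Pinnick oxidation should give 3α-hydroxy-15-(tert-butyldiphenylsilyloxy)labda-8(17),13E-dien-18-oic acid F9. Acetylation (Ac2O, DMAP, pyridine, then aqueous hydrolysis of the mixed anhydride) returns to the route at compound 30.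

**Further compounds**

F1 | step 14 | methyl (6E)-9-[(2S,3S)-3-(tert-butyldimethylsilyloxymethyl)-3-methyloxiran-2-yl]-7-methyl-3-oxonon-6-enoate | CC(C)(C)[Si](C)(C)OC[C@]1(C)O[C@H]1CC/C(C)=C/CCC(=O)CC(=O)OC
F2 | step 14 | C9-alkylated β-keto ester (C9 epimers) | CC(C)(C)[Si](C)(C)OC[C@]1(C)O[C@H]1CC/C(C)=C/CCC(=O)C(CC/C(C)=C/CO[Si](c1ccccc1)(c1ccccc1)C(C)(C)C)C(=O)OC
F3 | step 14 | methyl 3β-hydroxy-8-oxo-18-(tert-butyldimethylsilyloxy)-15-(tert-butyldiphenylsilyloxy)-17-norlabd-13E-ene-9-carboxylate (C9 configuration immaterial) | O=C1CC[C@@H]2[C@](C)(CC[C@H](O)[C@@]2(C)CO[Si](C)(C)C(C)(C)C)C1(CC/C(C)=C/CO[Si](c1ccccc1)(c1ccccc1)C(C)(C)C)C(=O)OC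
F4 | step 14 | 3β-hydroxy-18-(tert-butyldimethylsilyloxy)-15-(tert-butyldiphenylsilyloxy)-17-norlabd-13E-en-8-one | O=C1CC[C@@H]2[C@](C)(CC[C@H](O)[C@@]2(C)CO[Si](C)(C)C(C)(C)C)[C@H]1CC/C(C)=C/CO[Si](c1ccccc1)(c1ccccc1)C(C)(C)C
F5 | step 13 | tert-butyl{[(2S,3S)-3-[(3E,7Z)-8-iodo-3-methyl-7-(trimethylsilylmethyl)octa-3,7-dien-1-yl]-2-methyloxiran-2-yl]methoxy}dimethylsilane | CC(C)(C)[Si](C)(C)OC[C@]1(C)O[C@H]1CC/C(C)=C/CC/C(C[Si](C)(C)C)=C/I
F6 | step 13 | [(3E)-5-(tert-butyldiphenylsilyloxy)-3-methylpent-3-en-1-yl]zinc iodide | I[Zn]CC/C(C)=C/CO[Si](c1ccccc1)(c1ccccc1)C(C)(C)C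
F7 | step 18 | 15-(tert-butyldiphenylsilyloxy)labda-8(17),13E-diene-3α,18-diol | C=C1CC[C@@H]2[C@](C)(CC[C@@H](O)[C@@]2(C)CO)[C@H]1CC/C(C)=C/CO[Si](c1ccccc1)(c1ccccc1)C(C)(C)C
F8 | step 18 | 3α-hydroxy-15-(tert-butyldiphenylsilyloxy)labda-8(17),13E-dien-18-al | C=C1CC[C@@H]2[C@](C)(CC[C@@H](O)[C@@]2(C)C=O)[C@H]1CC/C(C)=C/CO[Si](c1ccccc1)(c1ccccc1)C(C)(C)C
F9 | step 18 | 3α-hydroxy-15-(tert-butyldiphenylsilyloxy)labda-8(17),13E-dien-18-oic acid | C=C1CC[C@@H]2[C@](C)(CC[C@@H](O)[C@@]2(C)C(=O)O)[C@H]1CC/C(C)=C/CO[Si](c1ccccc1)(c1ccccc1)C(C)(C)C
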